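## Retrosynthetic overview

1. The benzoquinone ring is not built. As in nature, a preformed aromatic nucleus (hydroquinone 3, generated from quinone 1) is C-prenylated and then oxidised; the nine-unit all-E chain comes intact from solanesol 2.
2. Ring–chain bond: Friedel–Crafts attack of 3 on the solanesyl cation gives hydroquinone 4, which 1 oxidises in the flask to ubiquinone-9 5. This arene-to-quinone change in the first step is the only ring event.
3. Stereocentre C35: terminal E-methyl hydroxylation (5 to 6), then OH-directed asymmetric hydrogenation of the ninth isoprene unit (6 via 7 and 8 to 9).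
4. C36–C37 bond (tenth unit): tosylate 10 is masked as hydroquinone 11, coupled with a prenyl Grignard reagent under copper catalysis (12) and reoxidised to target 13.

Assumption: side-chain carbons are numbered from the ring-bound CH2 (C1) outward, commercial solanesol is the all-E isomer, and the only stereocentre of the target (C35) is S.

## Route

Step 1
Reactants: 1 coenzyme Q0 (2,3-dimethoxy-5-methyl-1,4-benzoquinone); 2 all-E solanesol
Product: 5 ubiquinone-9, via ubiquinol-0 3 (not isolated), via ubiquinol-9 4 (not isolated)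
Conditions: 1 (2.0 equiv), Hantzsch ester (0.3 equiv), Sc(OTf)3 (10 mol %), CH2Cl2/MeNO2 3:1, 25 °C, Ar, 2 added over 4 h; AgNO3–SiO2 chromatography
Reagents that add atoms: none
Why: Proposed new method: Hantzsch ester reduces part of 1 to hydroquinone 3, whose only free ring position attacks the Sc(OTf)3-generated solanesyl allyl cation (Friedel–Crafts C-prenylation, the chemical counterpart of the aromatic prenyl-transfer step) to give 4, which is a stronger reductant than 3 and is therefore oxidised by 1 to 5 while 3 is regenerated (redox chain), so the acid-sensitive prenylated hydroquinone never accumulates; the closest known reactions are Lewis-acid Friedel–Crafts alkylation of ubiquinol-0, trimethylhydroquinone or menadiol with polyprenols and phytols followed by oxidation, and hydroquinone-initiated redox-chain alkylation of quinones with simple allylic electrophiles; the E geometry at C2=C3 is largely retained from the allyl cation and the minor 2Z isomer is removed on AgNO3–SiO2.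

Step 2
Reactants: 5 ubiquinone-9
Product: 6 36-hydroxyubiquinone-9
Conditions: SeO2 (0.3 equiv), t-BuOOH (3 equiv, 5.5 M in decane), salicylic acid (0.1 equiv), CH2Cl2, 0 to 25 °C, stopped near 50 % conversion, 5 recycled
Reagents that add atoms: selenium dioxide, O=[Se]=O (transfers the oxygen atom); tert-butyl hydroperoxide, CC(C)(C)OO (reoxidant and ultimate oxygen source)
Why: Sharpless SeO2/t-BuOOH allylic oxidation (ene reaction, then [2,3]-sigmatropic shift) attacks the least hindered terminal isopropylidene unit at its E-methyl group and gives the E allylic alcohol; the quinone is inert, and conversion is kept low because the eight internal trisubstituted alkenes compete statistically.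

Step 3
Reactants: 6 36-hydroxyubiquinone-9
Product: 9 (35S)-36-hydroxy-34,35-dihydroubiquinone-9, via 36-hydroxyubiquinol-9 7 (not isolated), via (35S)-36-hydroxy-34,35-dihydroubiquinol-9 8 (not isolated)
Conditions: H2 (50 atm), Ru(OAc)2[(S)-BINAP] (2 mol %), MeOH/CH2Cl2 2:1, 25 °C; then Ag2O, Et2O, 25 °C
Reagents that add atoms: none
Why: Noyori hydroxyl-directed asymmetric hydrogenation: the quinone is first reduced to hydroquinone 7, then only the alkene bound to ruthenium through the allylic OH is hydrogenated (the eight isolated trisubstituted alkenes behave like the C6=C7 bond of geraniol and stay), the (S)-BINAP complex being expected to add H2 to the same face of the O–C–C=C unit as in geraniol to (R)-citronellol, which here gives 35S (to be confirmed by Mosher analysis of 9, with the (R)-ligand as the remedy), and Ag2O returns 8 to the quinone.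

Step 4
Reactants: 9 (35S)-36-hydroxy-34,35-dihydroubiquinone-9
Product: 10 (35S)-36-tosyloxy-34,35-dihydroubiquinone-9
Conditions: TsCl (1.5 equiv), pyridine, CH2Cl2, 0 °C
Reagents that add atoms: p-toluenesulfonyl chloride, Cc1ccc(cc1)S(Cl)(=O)=O
Why: Standard sulfonylation of the only hydroxyl group; the fully substituted quinone has no free position for pyridine addition and the C35 centre is not involved.

Step 5
Reactants: 10 (35S)-36-tosyloxy-34,35-dihydroubiquinone-9
Product: 13 (35S)-34,35-dihydroubiquinone-10 (target), via (35S)-36-tosyloxy-34,35-dihydroubiquinol-9 11 (not isolated), via (35S)-34,35-dihydroubiquinol-10 12 (not isolated)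
Conditions: Na2S2O4, Et2O/H2O, 25 °C, organic layer dried under Ar; then prenylmagnesium chloride (6 equiv), CuI (10 mol %), THF, −30 to 0 °C; aq NH4Cl; then Ag2O, Et2O, 25 °C
Reagents that add atoms: prenylmagnesium chloride (3-methylbut-2-en-1-ylmagnesium chloride), CC(C)=CC[Mg]Cl
Why: Copper-catalysed sp3–sp3 cross-coupling of a primary tosylate with an allylic Grignard reagent (Fouquet–Schlosser/Linstrumelle type): dithionite masks the quinone as hydroquinone 11, two equivalents of Grignard reagent are spent on the phenols, the allylcopper species is expected to couple through its unsubstituted α-carbon so the prenyl terminus forms without allylic transposition, the stereocentre β to the reacting carbon is untouched, and Ag2O reoxidises 12 to the quinone.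

## Compound list

1 | coenzyme Q0, 2,3-dimethoxy-5-methylcyclohexa-2,5-diene-1,4-dione | COC1=C(OC)C(=O)C(C)=CC1=O | starting material
2 | all-E solanesol, (2E,6E,10E,14E,18E,22E,26E,30E)-3,7,11,15,19,23,27,31,35-nonamethylhexatriaconta-2,6,10,14,18,22,26,30,34-nonaen-1-ol | OC/C=C(\C)CC/C=C(\C)CC/C=C(\C)CC/C=C(\C)CC/C=C(\C)CC/C=C(\C)CC/C=C(\C)CC/C=C(\C)CCC=C(C)C | starting material
3 | ubiquinol-0, 2,3-dimethoxy-5-methylbenzene-1,4-diol | COc1c(OC)c(O)c(C)cc1O | intermediate
4 | ubiquinol-9, 2,3-dimethoxy-5-methyl-6-(all-E solanesyl)benzene-1,4-diol | COc1c(OC)c(O)c(C/C=C(\C)CC/C=C(\C)CC/C=C(\C)CC/C=C(\C)CC/C=C(\C)CC/C=C(\C)CC/C=C(\C)CC/C=C(\C)CCC=C(C)C)c(C)c1O | intermediate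
5 | ubiquinone-9, 2,3-dimethoxy-5-methyl-6-(all-E solanesyl)-1,4-benzoquinone | COC1=C(OC)C(=O)C(C/C=C(\C)CC/C=C(\C)CC/C=C(\C)CC/C=C(\C)CC/C=C(\C)CC/C=C(\C)CC/C=C(\C)CC/C=C(\C)CCC=C(C)C)=C(C)C1=O | intermediate
6 | 36-hydroxyubiquinone-9, 2-[(2E,6E,10E,14E,18E,22E,26E,30E,34E)-36-hydroxy-3,7,11,15,19,23,27,31,35-nonamethylhexatriaconta-2,6,10,14,18,22,26,30,34-nonaen-1-yl]-5,6-dimethoxy-3-methyl-1,4-benzoquinone | COC1=C(OC)C(=O)C(C/C=C(\C)CC/C=C(\C)CC/C=C(\C)CC/C=C(\C)CC/C=C(\C)CC/C=C(\C)CC/C=C(\C)CC/C=C(\C)CC/C=C(\C)CO)=C(C)C1=O | intermediate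
7 | 36-hydroxyubiquinol-9, the benzene-1,4-diol (hydroquinone) form of 6 | COc1c(OC)c(O)c(C/C=C(\C)CC/C=C(\C)CC/C=C(\C)CC/C=C(\C)CC/C=C(\C)CC/C=C(\C)CC/C=C(\C)CC/C=C(\C)CC/C=C(\C)CO)c(C)c1O | intermediate
8 | (35S)-36-hydroxy-34,35-dihydroubiquinol-9, the hydroquinone form of 9 | COc1c(OC)c(O)c(C/C=C(\C)CC/C=C(\C)CC/C=C(\C)CC/C=C(\C)CC/C=C(\C)CC/C=C(\C)CC/C=C(\C)CC/C=C(\C)CCC[C@H](C)CO)c(C)c1O | intermediate
9 | (35S)-36-hydroxy-34,35-dihydroubiquinone-9, 2-[(2E,6E,10E,14E,18E,22E,26E,30E,35S)-36-hydroxy-3,7,11,15,19,23,27,31,35-nonamethylhexatriaconta-2,6,10,14,18,22,26,30-octaen-1-yl]-5,6-dimethoxy-3-methyl-1,4-benzoquinone | COC1=C(OC)C(=O)C(C/C=C(\C)CC/C=C(\C)CC/C=C(\C)CC/C=C(\C)CC/C=C(\C)CC/C=C(\C)CC/C=C(\C)CC/C=C(\C)CCC[C@H](C)CO)=C(C)C1=O | intermediate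
10 | (35S)-36-tosyloxy-34,35-dihydroubiquinone-9, the p-toluenesulfonate of the primary alcohol of 9 | COC1=C(OC)C(=O)C(C/C=C(\C)CC/C=C(\C)CC/C=C(\C)CC/C=C(\C)CC/C=C(\C)CC/C=C(\C)CC/C=C(\C)CC/C=C(\C)CCC[C@H](C)COS(=O)(=O)c2ccc(C)cc2)=C(C)C1=O | intermediate
11 | (35S)-36-tosyloxy-34,35-dihydroubiquinol-9, the hydroquinone form of 10 | COc1c(OC)c(O)c(C/C=C(\C)CC/C=C(\C)CC/C=C(\C)CC/C=C(\C)CC/C=C(\C)CC/C=C(\C)CC/C=C(\C)CC/C=C(\C)CCC[C@H](C)COS(=O)(=O)c2ccc(C)cc2)c(C)c1O | intermediate
12 | (35S)-34,35-dihydroubiquinol-10, the hydroquinone form of 13 | COc1c(OC)c(O)c(C/C=C(\C)CC/C=C(\C)CC/C=C(\C)CC/C=C(\C)CC/C=C(\C)CC/C=C(\C)CC/C=C(\C)CC/C=C(\C)CCC[C@H](C)CCC=C(C)C)c(C)c1O | intermediate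
13 | (35S)-34,35-dihydroubiquinone-10, 2-[(2E,6E,10E,14E,18E,22E,26E,30E,35S)-3,7,11,15,19,23,27,31,35,39-decamethyltetraconta-2,6,10,14,18,22,26,30,38-nonaen-1-yl]-5,6-dimethoxy-3-methyl-1,4-benzoquinone | COC1=C(OC)C(=O)C(C/C=C(\C)CC/C=C(\C)CC/C=C(\C)CC/C=C(\C)CC/C=C(\C)CC/C=C(\C)CC/C=C(\C)CC/C=C(\C)CCC[C@H](C)CCC=C(C)C)=C(C)C1=O | target

## Step count and risk

Total step count: 5. Longest linear sequence: 5 steps (1 and 2 to 13).

The three steps most likely to fail:

**Step 1 (redox-chain prenylation).** The chain-carrying hydroquinone is present only in substoichiometric amount, so cation–alkene cyclisation of the solanesyl cation or 2E/2Z scrambling may dominate. Fallback with reversed polarity, setting out from 2 and coming back at 5: PBr3 (Et2O, 0 °C) converts 2 into solanesyl bromide F1. Me3SnLi (THF, −78 °C) then gives all-E solanesyltrimethylstannane F2. F2 adds to quinone 1 under BF3·OEt2 (CH2Cl2, −78 °C) by carbonyl 1,2-addition and [3,3] shift to the free ring carbon, giving hydroquinone 4 with the E geometry kept. Ag2O (Et2O) oxidises 4 to 5.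

**Step 3 (asymmetric hydrogenation).** The 2-methyl-2-alkenol class is less well documented than geraniol-type substrates, and the enantiomeric excess or the sense of induction may fall short. Fallback with a carboxylate as directing group, setting out from 6 and coming back at 9: MnO2 (CH2Cl2) gives the E enal F3. NaClO2/NaH2PO4 with 2-methyl-2-butene (t-BuOH/H2O) gives the E 2-methyl-2-enoic acid F4. Hydrogenation with Ru(OAc)2[(S)-H8-BINAP] (H2, MeOH) runs through the hydroquinone enoic acid F5 to the hydroquinone (S)-acid F6; this is the tiglic acid class, for which the (S)-ligand gives the (S)-2-methyl acid. LiAlH4 (THF, 0 °C) reduces the acid to the primary alcohol, which is 8, and Ag2O gives 9.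

**Step 5 (prenyl Grignard coupling).** The allylic Grignard reagent may couple through its γ-carbon, giving the 1,1-dimethylallyl isomer, or the phenolate-laden substrate may couple sluggishly. Fallback with a symmetric nucleophile and a metathesis end-capping, setting out from 10 and coming back at 13: 10 is reduced with Na2S2O4 to 11 as before. Allylmagnesium bromide (6 equiv) with CuI (THF, −30 to 0 °C) gives the terminal-alkene hydroquinone F7, for which no α/γ question exists. Ag2O gives the terminal-alkene quinone F8. Cross-metathesis of F8 with excess 2-methyl-2-butene (second-generation Grubbs catalyst, CH2Cl2, 40 °C) turns CH=CH2 into CH=C(CH3)2 and gives 13; the hindered internal trisubstituted alkenes and the quinone are expected to be left alone.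

Further compounds
F1 | step 1 | all-E solanesyl bromide | BrC/C=C(\C)CC/C=C(\C)CC/C=C(\C)CC/C=C(\C)CC/C=C(\C)CC/C=C(\C)CC/C=C(\C)CC/C=C(\C)CCC=C(C)C
F2 | step 1 | all-E solanesyltrimethylstannane | C[Sn](C)(C)C/C=C(\C)CC/C=C(\C)CC/C=C(\C)CC/C=C(\C)CC/C=C(\C)CC/C=C(\C)CC/C=C(\C)CC/C=C(\C)CCC=C(C)C
F3 | step 3 | (34E)-36-oxoubiquinone-9 (terminal E enal of 6) | COC1=C(OC)C(=O)C(C/C=C(\C)CC/C=C(\C)CC/C=C(\C)CC/C=C(\C)CC/C=C(\C)CC/C=C(\C)CC/C=C(\C)CC/C=C(\C)CC/C=C(\C)C=O)=C(C)C1=O
F4 | step 3 | (34E)-ubiquinone-9-36-oic acid (terminal E 2-methyl-2-enoic acid) | COC1=C(OC)C(=O)C(C/C=C(\C)CC/C=C(\C)CC/C=C(\C)CC/C=C(\C)CC/C=C(\C)CC/C=C(\C)CC/C=C(\C)CC/C=C(\C)CC/C=C(\C)C(=O)O)=C(C)C1=O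
F5 | step 3 | hydroquinone form of F4 | COc1c(OC)c(O)c(C/C=C(\C)CC/C=C(\C)CC/C=C(\C)CC/C=C(\C)CC/C=C(\C)CC/C=C(\C)CC/C=C(\C)CC/C=C(\C)CC/C=C(\C)C(=O)O)c(C)c1O
F6 | step 3 | (35S)-34,35-dihydroubiquinol-9-36-oic acid | COc1c(OC)c(O)c(C/C=C(\C)CC/C=C(\C)CC/C=C(\C)CC/C=C(\C)CC/C=C(\C)CC/C=C(\C)CC/C=C(\C)CC/C=C(\C)CCC[C@H](C)C(=O)O)c(C)c1O
F7 | step 5 | 2,3-dimethoxy-5-methyl-6-[(2E,6E,10E,14E,18E,22E,26E,30E,35S)-3,7,11,15,19,23,27,31,35-nonamethylnonatriaconta-2,6,10,14,18,22,26,30,38-nonaen-1-yl]benzene-1,4-diol | COc1c(OC)c(O)c(C/C=C(\C)CC/C=C(\C)CC/C=C(\C)CC/C=C(\C)CC/C=C(\C)CC/C=C(\C)CC/C=C(\C)CC/C=C(\C)CCC[C@H](C)CCC=C)c(C)c1O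
F8 | step 5 | 1,4-benzoquinone form of F7 | COC1=C(OC)C(=O)C(C/C=C(\C)CC/C=C(\C)CC/C=C(\C)CC/C=C(\C)CC/C=C(\C)CC/C=C(\C)CC/C=C(\C)CC/C=C(\C)CCC[C@H](C)CCC=C)=C(C)C1=O
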